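**Retrosynthetic overview**

- The target is a longipinane: the cyclobutane bond C4–C10 is cut last (C4 of a ring-A silyl dienol ether attacks a 9α,10α-epoxide), and the ester/hydroxyl pattern at O7, O8, O9 is set by staged protection.
- Structural feature used: in the seven-membered ring C5–C6–C7–C8–C9–C10–C11, C7 carries oxygen next to quaternary C6 and C11 is α to the C1 ketone. Joining C7 and C11 through that oxygen gives an 8-oxabicyclo[3.2.1]octenone, the signature of a pyrylium ylide adduct; SmI2 removes the bridge once C1 is a ketone.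
- Key disconnection: C6–C7 and C5–C11, by intramolecular (5+2) cycloaddition of a 3-oxidopyrylium with the tethered prenyl alkene. The (R)-C1 silyloxy centre selects the face.
- The ylide precursor (acetoxypyranone 18) comes from 3-methylfuran-2-carbaldehyde by C5 hydroxymethylation, asymmetric propyne addition, Red-Al/I2, Negishi prenylation and Achmatowicz oxidation.
- Ring order: furan → pyranone (step 8) → seven-membered ring and cyclohexene together (step 10) → ether bridge cut (step 16) → cyclobutane (step 22).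

Key step: step 10

Remark 1 (convention): atoms are numbered C1–C11 as in the target (ring A = C1–C2–C3–C4–C5–C11, ring B = C5–C6–C7–C8–C9–C10–C11); β is the face of ring B carrying O7 and C4, α the other face.

Remark 2 (assumption): the (R,R)-ProPhenol–zinc catalyst is assumed to deliver propyne to the Re face of aldehyde 5; if Mosher analysis of 8 shows the opposite, the (S,S)-ligand is used.

Step 1
Reactants: 1 3-methylfuran-2-carbaldehyde
Product: 4 5-(hydroxymethyl)-3-methylfuran-2-carbaldehyde, via lithium amino alkoxide 2 (not isolated), via C5-lithio amino alkoxide 3 (not isolated)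
Conditions: N-methylpiperazine, n-BuLi, THF, −78 °C; add 1; n-BuLi, −78 → −20 °C; (CH2O)n, −78 °C → rt; aq NH4Cl
Reagents that add atoms: formaldehyde (from paraformaldehyde), C=O
Why: The lithium amide masks the aldehyde as an α-amino alkoxide, n-BuLi then removes the only ring α-proton (C5, the C3 site being blocked by methyl) and the furyllithium is hydroxymethylated (Comins in-situ protection and directed lithiation of a furfural).

Step 2
Reactants: 4 5-(hydroxymethyl)-3-methylfuran-2-carbaldehyde
Product: 5 3-methyl-5-[(triethylsilyloxy)methyl]furan-2-carbaldehyde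
Conditions: TESCl, imidazole, CH2Cl2, 0 °C
Reagents that add atoms: chlorotriethylsilane, CC[Si](Cl)(CC)CC
Why: Standard silylation of a primary alcohol; the TES ether tolerates the organometallic steps and is later removed beside a secondary TBS ether.

Step 3
Reactants: 5 3-methyl-5-[(triethylsilyloxy)methyl]furan-2-carbaldehyde; 6 propyne
Product: 8 (R)-1-{3-methyl-5-[(triethylsilyloxy)methyl]furan-2-yl}but-2-yn-1-ol, via propynylzinc 7 (not isolated)
Conditions: (R,R)-ProPhenol (10 mol %), Ph3PO (20 mol %), Me2Zn, toluene, 0 °C; aq NH4Cl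
Reagents that add atoms: none
Why: Zinc–ProPhenol catalysed enantioselective alkynylation of a heteroaromatic aldehyde; Re-face delivery of the alkynyl group sets C1 as R (O > furyl > alkynyl > H), the only stereocentre the route introduces from outside.

Step 4
Reactants: 8 (R)-1-{3-methyl-5-[(triethylsilyloxy)methyl]furan-2-yl}but-2-yn-1-ol
Product: 10 (R,Z)-3-iodo-1-{3-methyl-5-[(triethylsilyloxy)methyl]furan-2-yl}but-2-en-1-ol, via alkenylalanate 9 (not isolated)
Conditions: Red-Al, THF, 0 °C → rt; EtOAc; I2, THF, −78 → 0 °C; aq Rochelle salt, Na2S2O3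
Reagents that add atoms: iodine, II
Why: Alkoxide-directed trans-hydroalumination of the propargylic alcohol places aluminium on the distal carbon cis to C1, and iodinolysis with retention gives the (Z)-γ-iodo allylic alcohol (Corey-type trisubstituted alkene synthesis).

Step 5
Reactants: 10 (R,Z)-3-iodo-1-{3-methyl-5-[(triethylsilyloxy)methyl]furan-2-yl}but-2-en-1-ol
Product: 11 tert-butyldimethylsilyl ether of 10
Conditions: TBSCl, imidazole, DMF, rt
Reagents that add atoms: tert-butyldimethylsilyl chloride, CC(C)(C)[Si](C)(C)Cl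
Why: Routine silylation of the secondary alcohol; the bulky silyloxy group at C1 is the later control element of the cycloaddition.

Step 6
Reactants: 11 tert-butyldimethylsilyl ether of 10; 12 prenyl bromide
Product: 15 (R,Z)-1-(tert-butyldimethylsilyloxy)-3,6-dimethyl-1-{3-methyl-5-[(triethylsilyloxy)methyl]furan-2-yl}hepta-2,5-diene, via alkenyllithium 13 (not isolated), via alkenylzinc chloride 14 (not isolated)
Conditions: t-BuLi (2.1 equiv), Et2O, −78 °C; ZnCl2, THF, −78 → 0 °C; Pd(PPh3)4 (5 mol %), 12, 0 °C → rt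
Reagents that add atoms: none
Why: Iodine–lithium exchange and transmetallation to zinc at low temperature keep the alkene geometry and outrun 1,4-silyl migration, and the Negishi alkenyl–allyl coupling joins the prenyl unit at its unsubstituted terminus with retention, giving the Z skipped diene (C1 and C4 cis).

Step 7
Reactants: 15 bis-silyl ether
Product: 16 {5-[(R,Z)-1-(tert-butyldimethylsilyloxy)-3,6-dimethylhepta-2,5-dien-1-yl]-4-methylfuran-2-yl}methanol
Conditions: HF·pyridine, pyridine, THF, 0 °C
Reagents that add atoms: none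
Why: Buffered fluoride cleaves the primary TES ether much faster than the hindered secondary TBS ether and avoids acid ionisation of the furfurylic, allylic C1–O bond.

Step 8
Reactants: 16 furfuryl alcohol
Product: 17 6-hydroxy-5-methyl-6-[(R,Z)-1-(tert-butyldimethylsilyloxy)-3,6-dimethylhepta-2,5-dien-1-yl]-2H-pyran-3(6H)-one (C11 lactol, both anomers, one drawn)
Conditions: NBS (1.05 equiv), NaHCO3, NaOAc, THF/H2O 4:1, 0 °C
Reagents that add atoms: water, O
Why: Achmatowicz oxidative ring expansion; the furan, far more electron-rich than the trisubstituted alkenes, is opened to the Z-enedione and the free primary hydroxyl closes on the C11 carbonyl, so CH2–O becomes C7–O of the pyranone.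

Step 9
Reactants: 17 hydroxypyranone
Product: 18 6-acetoxy-5-methyl-6-[(R,Z)-1-(tert-butyldimethylsilyloxy)-3,6-dimethylhepta-2,5-dien-1-yl]-2H-pyran-3(6H)-one (both C11 anomers, one drawn)
Conditions: Ac2O, Et3N, DMAP (cat.), CH2Cl2, 0 °C
Reagents that add atoms: acetic anhydride, CC(=O)OC(C)=O
Why: DMAP-catalysed acetylation of the tertiary lactol gives the ylide precursor; the anomeric configuration is lost in the next step.

Step 10
Reactants: 18 acetoxypyranone
Product: 20 (1R,5R,7S,11R)-1-(tert-butyldimethylsilyloxy)-7β,11β-epoxy-3,6,6,10-tetramethyl ring A/ring B bicycle-2,9-dien-8-one (H-5 α), via 3-oxidopyrylium ylide 19 (not isolated)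
Conditions: DBU (1.5 equiv), MeCN (0.01 M), rt → 60 °C
Reagents that add atoms: none
Why: DBU removes a C7 proton and acetate leaves from C11, giving the planar 3-oxidopyrylium 19, whose termini C7 and C11 add suprafacially to the tethered C5=C6 alkene in one thermal step (intramolecular oxidopyrylium–alkene (5+2) cycloaddition of an Achmatowicz-derived acetoxypyranone, the Hendrickson–Sammes–Wender reaction type). The seven-membered carbocycle C5–C6–C7–C8–C9–C10–C11 closes as the two-carbon bridge of the 8-oxabicyclo[3.2.1]octenone, and the cyclohexene C1–C2–C3–C4–C5–C11 closes through the four-atom tether when C5–C11 forms, the Z C2=C3 alkene already holding C1 and C4 cis. C7 and C11 are set together because both bonds form on one face of the ylide, and C5 is set by the tether, which can span C11 and C5 only with C4 exo (syn to the oxygen bridge, H-5 endo). The face is chosen by the (R)-C1 centre: with C2 reaching towards the alkene, the C1 hydrogen lies in the ylide plane beside the C10 methyl (minimal A(1,3) strain) and the silyloxy group stands anti to the forming C5–C11 bond, pseudo-equatorial on the new cyclohexene, whereas addition to the other face would press the silyloxy group against the C10 methyl. The step needs regio-, exo/endo- and facial selectivity: the tether length secures the first two (C6 must meet C7, which also builds the quaternary centre intramolecularly), the C1 centre the third, and high dilution holds back ylide dimerisation.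

Step 11
Reactants: 20 cycloadduct
Product: 21 8α-alcohol of 20 (hydroxyl trans to O7)
Conditions: NaBH4, CeCl3·7H2O, MeOH, −78 → −40 °C
Reagents that add atoms: none
Why: Luche 1,2-reduction; hydride reaches C8 from the face of the oxygen bridge because the other face is covered by the endo methyl on C6, so the hydroxyl ends α.

Step 12
Reactants: 21 8α-alcohol
Product: 22 8α-(4-methoxybenzyl) ether of 21
Conditions: NaH, PMBCl, Bu4NI (cat.), DMF, 0 °C → rt
Reagents that add atoms: 4-methoxybenzyl chloride, COc1ccc(CCl)cc1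
Why: Williamson etherification; the PMB ether survives fluoride, oxidation, base and SmI2 and is removed oxidatively when the hydroxyl is needed to direct the epoxidation.

Step 13
Reactants: 22 PMB ether
Product: 23 (1R)-1-alcohol (TBS removed)
Conditions: TBAF, THF, 0 °C → rt
Reagents that add atoms: none
Why: Fluoride cleavage of the silyl ether once the C1 centre has done its work.

Step 14
Reactants: 23 1-alcohol
Product: 24 7β,11β-epoxy-8α-(4-methoxybenzyloxy)-bicycle-2,9-dien-1-one (ring-A enone)
Conditions: Dess–Martin periodinane, NaHCO3, CH2Cl2, 0 °C → rt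
Reagents that add atoms: none
Why: Oxidation of the allylic alcohol removes the C1 stereocentre and makes C11–O an α-alkoxy ketone bond, the one SmI2 will cut.

Step 15
Reactants: 24 ring-A enone
Product: 26 7β,11β-epoxy-8α-(4-methoxybenzyloxy)-bicycle-3,9-dien-1-one (deconjugated ketone), via potassium dienolate 25 (not isolated)
Conditions: KOt-Bu, t-BuOH/THF, 0 °C → rt; inverse quench into 10 % aq AcOH, 0 °C
Reagents that add atoms: none
Why: Ringold–Malhotra-type deconjugation; with C11 quaternary only γ-protons are acidic, the equilibrated endocyclic dienolate is protonated kinetically at C2, and the alkene is stored at C3=C4 so that the later enolisation goes to C2 and not to C11.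

Step 16
Reactants: 26 deconjugated bridged ketone
Product: 28 7β-hydroxy-8α-(4-methoxybenzyloxy)-cis-fused bicycle-3,9-dien-1-one (H-5 α, H-11 α), via samarium enolate 27 (not isolated)
Conditions: SmI2 (2.5 equiv), MeOH (4 equiv), THF, −78 °C
Reagents that add atoms: none
Why: SmI2 reductive cleavage of the α-alkoxy ketone breaks C11–O and frees O7; methanol protonates the enolate at C11 on the face away from C6 and its methyls, giving the cis ring fusion required for the cyclobutane.

Step 17
Reactants: 28 hydroxy ketone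
Product: 29 7β-triethylsilyl ether of 28
Conditions: TESOTf, 2,6-lutidine, CH2Cl2, −78 °C
Reagents that add atoms: triethylsilyl trifluoromethanesulfonate, CC[Si](CC)(CC)OS(=O)(=O)C(F)(F)F
Why: Fast low-temperature silylation of the hindered neopentyl alcohol under conditions too mild to move the deconjugated alkenes.

Step 18
Reactants: 29 PMB ether
Product: 30 7β-(triethylsilyloxy)-8α-hydroxy-bicycle-3,9-dien-1-one
Conditions: DDQ, CH2Cl2/pH 7 buffer, 0 °C
Reagents that add atoms: none
Why: Oxidative cleavage of the PMB ether under near-neutral conditions frees the allylic 8α-hydroxyl.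

Step 19
Reactants: 30 allylic alcohol
Product: 31 9α,10α-epoxide of 30
Conditions: VO(acac)2 (5 mol %), t-BuOOH (decane), CH2Cl2, 0 °C → rt
Reagents that add atoms: tert-butyl hydroperoxide, CC(C)(C)OO
Why: Vanadium-catalysed hydroxyl-directed epoxidation delivers oxygen to C9=C10 syn to the 8α-hydroxyl and leaves the isolated C3=C4 alkene alone, setting C9 and placing the C10–O bond anti to C4.

Step 20
Reactants: 31 epoxy alcohol; 32 (R)-2-methylbutanoic acid
Product: 33 8α-[(R)-2-methylbutanoyl] ester of 31
Conditions: DIC, DMAP (0.1 equiv), CH2Cl2, 0 °C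
Reagents that add atoms: none
Why: Steglich esterification installs the final C8 ester before the ring closure, with little DMAP and low temperature to spare the acid stereocentre and the deconjugated ketone.

Step 21
Reactants: 33 epoxy keto ester
Product: 35 1-(tert-butyldimethylsilyloxy)-1,3-diene (ring-A silyl dienol ether) of 33, via lithium dienolate 34 (not isolated)
Conditions: LiHMDS (1.05 equiv), THF, −78 °C; TBSCl, DMPU, −78 → −30 °C
Reagents that add atoms: tert-butyldimethylsilyl chloride, CC(C)(C)[Si](C)(C)Cl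
Why: LiHMDS removes the doubly activated C2 proton, far more acidic than the tertiary C11–H or the ester α-H, so the β-epoxide is not eliminated, and O-silylation gives the linear dienol ether with C4 as its nucleophilic terminus.

Step 22
Reactants: 35 silyl dienol ether epoxide
Product: 36 7β-(triethylsilyloxy)-8α-[(R)-2-methylbutanoyloxy]-9α-(tert-butyldimethylsilyloxy)longipin-2-en-1-one
Conditions: TBSOTf (0.2 equiv), 2,6-di-tert-butyl-4-methylpyridine (0.3 equiv), CH2Cl2, −78 → −40 °C
Reagents that add atoms: none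
Why: Proposed new method: silylation of the epoxide oxygen makes tertiary C10 electrophilic, and C4 of the dienol ether, three atoms away (C4–C5–C11–C10) and anti to the C10–O bond, attacks it in a 4-exo-tet vinylogous Mukaiyama alkylation; collapse of the silyloxocarbenium ion returns the C1 enone and TBSOTf, so the silyl group ends on O9, inversion at C10 and the cis ring fusion fix C10 and C4, and C9 keeps the epoxide configuration; the closest known reactions are γ-selective Lewis-acid alkylation of silyl dienol ethers, Lewis-acid opening of tertiary epoxides by enol silanes, and the 4-exo preference of Stork carbanion–epoxide cyclisations, but their combination into a cyclobutane has not been shown.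

Step 23
Reactants: 36 bis-silyl tricycle
Product: 37 7β-hydroxy-8α-[(R)-2-methylbutanoyloxy]-9α-(tert-butyldimethylsilyloxy)longipin-2-en-1-one
Conditions: HF·pyridine, pyridine, THF, 0 °C
Reagents that add atoms: none
Why: The TES ether is cleaved selectively beside the more robust neopentyl TBS ether; the tricyclic enone has a bridgehead α-carbon and cannot enolise.

Step 24
Reactants: 37 7β-alcohol; 38 angelic acid
Product: 40 7β-angeloyloxy-8α-[(R)-2-methylbutanoyloxy]-9α-(tert-butyldimethylsilyloxy)longipin-2-en-1-one, via mixed anhydride 39 (not isolated)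
Conditions: 38, 2,4,6-trichlorobenzoyl chloride, Et3N, toluene, rt; then 37, toluene, 80 °C
Reagents that add atoms: none
Why: Yamaguchi mixed-anhydride acylation without DMAP is the usual way to esterify a hindered alcohol with angelic acid while keeping the Z geometry; O9 is still silylated, so only O7 reacts.

Step 25
Reactants: 40 silyl ether
Product: 41 (4R,5S,7S,8S,9S,10R,11R)-7-angeloyloxy-9-hydroxy-8-[(R)-2-methylbutanoyloxy]longipin-2-en-1-one (CNP0206166.1)
Conditions: HF·pyridine, THF, 0 °C → rt
Reagents that add atoms: none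
Why: Acidic fluoride removes the last silyl group without acyl migration or angelate isomerisation.

**Compound list**

1 | 3-methylfuran-2-carbaldehyde | Cc1ccoc1C=O | starting material
2 | lithium α-(4-methylpiperazin-1-yl) alkoxide of 1 | Cc1ccoc1C(O[Li])N1CCN(C)CC1 | intermediate
3 | 5-lithio derivative of 2 | Cc1cc([Li])oc1C(O[Li])N1CCN(C)CC1 | intermediate
4 | 5-(hydroxymethyl)-3-methylfuran-2-carbaldehyde | Cc1cc(CO)oc1C=O | intermediate
5 | 3-methyl-5-[(triethylsilyloxy)methyl]furan-2-carbaldehyde | Cc1cc(CO[Si](CC)(CC)CC)oc1C=O | intermediate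
6 | propyne | CC#C | starting material
7 | methyl(prop-1-ynyl)zinc | CC#C[Zn]C | intermediate
8 | (R)-1-{3-methyl-5-[(triethylsilyloxy)methyl]furan-2-yl}but-2-yn-1-ol | CC#C[C@@H](O)c1oc(CO[Si](CC)(CC)CC)cc1C | intermediate
9 | sodium cyclic alkenyl(alkoxy)bis(2-methoxyethoxy)aluminate from 8 | CC1=C[C@H](c2oc(CO[Si](CC)(CC)CC)cc2C)O[Al-]1(OCCOC)OCCOC.[Na+] | intermediate
10 | (R,Z)-3-iodo-1-{3-methyl-5-[(triethylsilyloxy)methyl]furan-2-yl}but-2-en-1-ol | C/C(I)=C/[C@@H](O)c1oc(CO[Si](CC)(CC)CC)cc1C | intermediate
11 | tert-butyldimethylsilyl ether of 10 | C/C(I)=C/[C@@H](O[Si](C)(C)C(C)(C)C)c1oc(CO[Si](CC)(CC)CC)cc1C | intermediate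
12 | prenyl bromide (1-bromo-3-methylbut-2-ene) | CC(C)=CCBr | starting material
13 | (Z)-alkenyllithium from 11 | C/C([Li])=C/[C@@H](O[Si](C)(C)C(C)(C)C)c1oc(CO[Si](CC)(CC)CC)cc1C | intermediate
14 | (Z)-alkenylzinc chloride from 11 | C/C([Zn]Cl)=C/[C@@H](O[Si](C)(C)C(C)(C)C)c1oc(CO[Si](CC)(CC)CC)cc1C | intermediate
15 | (R,Z)-1-(tert-butyldimethylsilyloxy)-3,6-dimethyl-1-{3-methyl-5-[(triethylsilyloxy)methyl]furan-2-yl}hepta-2,5-diene | C/C(CC=C(C)C)=C/[C@@H](O[Si](C)(C)C(C)(C)C)c1oc(CO[Si](CC)(CC)CC)cc1C | intermediate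
16 | {5-[(R,Z)-1-(tert-butyldimethylsilyloxy)-3,6-dimethylhepta-2,5-dien-1-yl]-4-methylfuran-2-yl}methanol | C/C(CC=C(C)C)=C/[C@@H](O[Si](C)(C)C(C)(C)C)c1oc(CO)cc1C | intermediate
17 | 6-hydroxy-5-methyl-6-[(R,Z)-1-(tert-butyldimethylsilyloxy)-3,6-dimethylhepta-2,5-dien-1-yl]-2H-pyran-3(6H)-one (one anomer drawn) | O[C@]1(OCC(=O)C=C1C)[C@H](O[Si](C)(C)C(C)(C)C)/C=C(/C)CC=C(C)C | intermediate
18 | 6-acetoxy-5-methyl-6-[(R,Z)-1-(tert-butyldimethylsilyloxy)-3,6-dimethylhepta-2,5-dien-1-yl]-2H-pyran-3(6H)-one (one anomer drawn) | CC(=O)O[C@]1(OCC(=O)C=C1C)[C@H](O[Si](C)(C)C(C)(C)C)/C=C(/C)CC=C(C)C | intermediate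
19 | 3-oxidopyrylium ylide from 18 | [O-]c1c[o+]c([C@H](O[Si](C)(C)C(C)(C)C)/C=C(/C)CC=C(C)C)c(C)c1 | intermediate
20 | (1R,5R,7S,11R)-1-(tert-butyldimethylsilyloxy)-7β,11β-epoxy-3,6,6,10-tetramethyl-bicycle-2,9-dien-8-one | O1[C@@H]2C(=O)C=C(C)[C@@]1([C@H](O[Si](C)(C)C(C)(C)C)C=C(C)C3)[C@H]3C2(C)C | intermediate
21 | 8α-alcohol of 20 | O1[C@@H]2[C@@H](O)C=C(C)[C@@]1([C@H](O[Si](C)(C)C(C)(C)C)C=C(C)C3)[C@H]3C2(C)C | intermediate
22 | 8α-(4-methoxybenzyl) ether of 21 | O1[C@@H]2[C@@H](OCc4ccc(OC)cc4)C=C(C)[C@@]1([C@H](O[Si](C)(C)C(C)(C)C)C=C(C)C3)[C@H]3C2(C)C | intermediate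
23 | (1R)-1-alcohol from 22 | O1[C@@H]2[C@@H](OCc4ccc(OC)cc4)C=C(C)[C@@]1([C@H](O)C=C(C)C3)[C@H]3C2(C)C | intermediate
24 | 7β,11β-epoxy-8α-(4-methoxybenzyloxy)-bicycle-2,9-dien-1-one | O1[C@@H]2[C@@H](OCc4ccc(OC)cc4)C=C(C)[C@@]1(C(=O)C=C(C)C3)[C@H]3C2(C)C | intermediate
25 | potassium 1,3-dienolate of 24 | O1[C@@H]2[C@@H](OCc4ccc(OC)cc4)C=C(C)[C@@]1(C([O-])=CC(C)=C3)[C@H]3C2(C)C.[K+] | intermediate
26 | 7β,11β-epoxy-8α-(4-methoxybenzyloxy)-bicycle-3,9-dien-1-one | O1[C@@H]2[C@@H](OCc4ccc(OC)cc4)C=C(C)[C@@]1(C(=O)CC(C)=C3)[C@H]3C2(C)C | intermediate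
27 | bis(diiodosamarium) enolate/alkoxide from 26 | I[Sm](I)O[C@@H]1[C@@H](OCc2ccc(OC)cc2)C=C(C)C3=C(O[Sm](I)I)CC(C)=C[C@@H]3C1(C)C | intermediate
28 | 7β-hydroxy-8α-(4-methoxybenzyloxy)-cis-fused bicycle-3,9-dien-1-one (H-5 α, H-11 α) | O[C@@H]1[C@@H](OCc2ccc(OC)cc2)C=C(C)[C@@H]3C(=O)CC(C)=C[C@@H]3C1(C)C | intermediate
29 | 7β-triethylsilyl ether of 28 | CC[Si](CC)(CC)O[C@@H]1[C@@H](OCc2ccc(OC)cc2)C=C(C)[C@@H]3C(=O)CC(C)=C[C@@H]3C1(C)C | intermediate
30 | 7β-(triethylsilyloxy)-8α-hydroxy-bicycle-3,9-dien-1-one | CC[Si](CC)(CC)O[C@@H]1[C@@H](O)C=C(C)[C@@H]3C(=O)CC(C)=C[C@@H]3C1(C)C | intermediate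
31 | 9α,10α-epoxide of 30 | CC[Si](CC)(CC)O[C@@H]1[C@@H](O)[C@H]4O[C@@]4(C)[C@@H]3C(=O)CC(C)=C[C@@H]3C1(C)C | intermediate
32 | (R)-2-methylbutanoic acid | OC(=O)[C@H](C)CC | starting material
33 | 8α-[(R)-2-methylbutanoyl] ester of 31 | CC[Si](CC)(CC)O[C@@H]1[C@@H](OC(=O)[C@H](C)CC)[C@H]4O[C@@]4(C)[C@@H]3C(=O)CC(C)=C[C@@H]3C1(C)C | intermediate
34 | lithium 1,3-dienolate of 33 | CC[Si](CC)(CC)O[C@@H]1[C@@H](OC(=O)[C@H](C)CC)[C@H]4O[C@@]4(C)[C@@H]3C(O[Li])=CC(C)=C[C@@H]3C1(C)C | intermediate
35 | 1-(tert-butyldimethylsilyloxy)-1,3-diene (silyl dienol ether) of 33 | CC[Si](CC)(CC)O[C@@H]1[C@@H](OC(=O)[C@H](C)CC)[C@H]4O[C@@]4(C)[C@@H]3C(O[Si](C)(C)C(C)(C)C)=CC(C)=C[C@@H]3C1(C)C | intermediate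
36 | 7β-(triethylsilyloxy)-8α-[(R)-2-methylbutanoyloxy]-9α-(tert-butyldimethylsilyloxy)longipin-2-en-1-one | CC[Si](CC)(CC)O[C@@H]1[C@@H](OC(=O)[C@H](C)CC)[C@@H](O[Si](C)(C)C(C)(C)C)[C@@]2(C)[C@@H]3C(=O)C=C(C)[C@H]2[C@@H]3C1(C)C | intermediate
37 | 7β-hydroxy-8α-[(R)-2-methylbutanoyloxy]-9α-(tert-butyldimethylsilyloxy)longipin-2-en-1-one | O[C@@H]1[C@@H](OC(=O)[C@H](C)CC)[C@@H](O[Si](C)(C)C(C)(C)C)[C@@]2(C)[C@@H]3C(=O)C=C(C)[C@H]2[C@@H]3C1(C)C | intermediate
38 | angelic acid ((Z)-2-methylbut-2-enoic acid) | C/C=C(/C)C(=O)O | starting material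
39 | angelic 2,4,6-trichlorobenzoic anhydride | C/C=C(/C)C(=O)OC(=O)c1c(Cl)cc(Cl)cc1Cl | intermediate
40 | 7β-angeloyloxy-8α-[(R)-2-methylbutanoyloxy]-9α-(tert-butyldimethylsilyloxy)longipin-2-en-1-one | C/C=C(/C)C(=O)O[C@@H]1[C@@H](OC(=O)[C@H](C)CC)[C@@H](O[Si](C)(C)C(C)(C)C)[C@@]2(C)[C@@H]3C(=O)C=C(C)[C@H]2[C@@H]3C1(C)C | intermediate
41 | (4R,5S,7S,8S,9S,10R,11R)-7-angeloyloxy-9-hydroxy-8-[(R)-2-methylbutanoyloxy]longipin-2-en-1-one | C/C=C(/C)C(=O)O[C@@H]1[C@@H](OC(=O)[C@H](C)CC)[C@@H](O)[C@@]2(C)[C@@H]3C(=O)C=C(C)[C@H]2[C@@H]3C1(C)C | target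

**Step count and risks**

Total step count: 25. Longest linear sequence: 25 steps (1 → 41); propyne, prenyl bromide and the two acids are bought.

Steps most likely to fail:

1. Step 22 (Proposed new method). The silyl-activated tertiary epoxide may lose the C11 proton to give the conjugated C10=C11 enone, shift hydride from C9, or be attacked through C2 instead of C4, before the strained C4–C10 bond forms. The fallback leaves the cationic manifold and uses two known elements: the ATPH protocol for γ-selective reactions of dienolates and the Stork 4-exo carbanion–epoxide closure. It sets out from 33: the ketone is complexed with aluminium tris(2,6-diphenylphenoxide) (2.2 equiv, toluene, −78 °C) and deprotonated at C2 with lithium tetramethylpiperidide. The bulky aluminium shields C2 and the C11 side, so the dienolate can react only through C4, which opens the aluminium-bound epoxide at C10 to give the tricyclic 9α-alcohol F1. F1 is silylated (TBSOTf, 2,6-lutidine) and the route is rejoined at 36.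

2. Step 10. Addition to a trisubstituted alkene through a six-membered tether is slow, so ylide dimerisation can win, and incomplete facial bias from C1 would erode the enantiomeric series. The fallback replaces the neutral ylide by a cationic five-atom partner that cannot dimerise. It sets out from 18: TBSOTf (2.2 equiv) and 2,6-di-tert-butyl-4-methylpyridine in CH2Cl2 (−78 → −20 °C) remove acetate and silylate the C8 oxygen, giving the 3-silyloxypyrylium triflate F2. The electron-rich prenyl alkene attacks C11 through C5, and the tertiary C6 cation closes on C7 of the enol silane, giving the O-silyl oxocarbenium salt F3 under the same tether and A(1,3) control. Aqueous NaHCO3 work-up desilylates F3 and the route is rejoined at 20.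

3. Step 16. Protonation of the samarium enolate may occur partly from the wrong face (trans fusion), and Sm(III) alkoxides may move the C3=C4 or C9=C10 alkene into conjugation. The fallback separates C–O cleavage from C–H formation. It sets out from 26: SmI2 in THF at −78 °C without proton source, then TMSCl/Et3N, gives the isolable bis-trimethylsilyl enol ether F4. F4 is protonated at C11 under reagent control with a Lewis-acid-assisted chiral Brønsted acid (BINOL·SnCl4, toluene, −78 °C; both antipodes available), and mild acidic work-up frees O7. The route is rejoined at 28.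

Further compounds

F1 | step 22 | 7β-(triethylsilyloxy)-8α-[(R)-2-methylbutanoyloxy]-9α-hydroxylongipin-2-en-1-one | CC[Si](CC)(CC)O[C@@H]1[C@@H](OC(=O)[C@H](C)CC)[C@@H](O)[C@@]2(C)[C@@H]3C(=O)C=C(C)[C@H]2[C@@H]3C1(C)C
F2 | step 10 | 3-(tert-butyldimethylsilyloxy)pyrylium triflate from 18 | CC(C)(C)[Si](C)(C)Oc1c[o+]c([C@H](O[Si](C)(C)C(C)(C)C)/C=C(/C)CC=C(C)C)c(C)c1.[O-]S(=O)(=O)C(F)(F)F
F3 | step 10 | O8-silyl oxocarbenium triflate of cycloadduct 20 | O1[C@@H]2C(=[O+][Si](C)(C)C(C)(C)C)C=C(C)[C@@]1([C@H](O[Si](C)(C)C(C)(C)C)C=C(C)C3)[C@H]3C2(C)C.[O-]S(=O)(=O)C(F)(F)F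
F4 | step 16 | 1,7-bis(trimethylsilyloxy) 1(11)-enol ether from 26 | C[Si](C)(C)O[C@@H]1[C@@H](OCc2ccc(OC)cc2)C=C(C)C3=C(O[Si](C)(C)C)CC(C)=C[C@@H]3C1(C)C
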